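**Retrosynthetic overview**
1. Ring C (C8, C9, C11–C14: carbonyls at C11 and C14, hydroxyl on C12, isopropyl on C13, fused to ring B at C8–C9) is a 2-hydroxy-1,4-benzoquinone, i.e. the oxidised enol form of a cyclohexane-1,2,4-trione. It is opened at C12–C13 (Dieckmann closure of an isovaleryl ketone onto an oxalyl ester); the trione aromatises to the benzene-1,2,4-triol, which air oxidises to the quinone.
2. The Dieckmann precursor 19 (ring B ketone, isovaleryl on C8, methoxalyl on C9) comes from enone 11 by a tandem Mukaiyama–Michael (glycolate ketene silyl acetal to C9) / aldol (isovaleraldehyde at C8) reaction and oxidation of both carbinols.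
3. Enone 11 with C5 and C10 comes from an enantioselective Diels–Alder reaction of aminosiloxydiene 4 with (E)-2-methyl-4-oxopent-2-enal; the aldehyde becomes the propanoate chain and the acetyl group the isopropenyl group before the enone is unmasked.
4. Ring order: ring B (Diels–Alder), then ring C (Dieckmann with aromatisation); ring A is absent (3,4-seco skeleton).

Key step: step 9

**Remarks**
- Locants in the discussion follow abietane numbering: C5 (CH bearing isopropenyl), C6 (CH2), C7 (ring B ketone), C8/C9 (ring fusion), C10 (quaternary, methyl and C1–C3 propanoate chain), C11–C14 (ring C). Names use systematic numbering.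
- Assumption: the sense of induction of the diol catalyst in step 2 parallels that with 2-substituted acroleins; the (R,R) catalyst is written, and its antipode is to be used if the opposite sense is found.
- The oxalyl ester is a methyl ester, so that the alkoxide expelled in step 9 is the same as that of the side-chain ester.
- The amine-bearing carbon in 6–10 and C8, C9, C11, C14 in 16–19 are expected as mixtures (C8/C9 drawn trans). All of these centres become sp2 later. 19 is drawn as the triketo tautomer.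

**Route**

Step 1
Reactants: 1 methylglyoxal (40% aqueous solution); 2 2-(triphenylphosphoranylidene)propanal
Product: 3 (E)-2-methyl-4-oxopent-2-enal
Conditions: CH2Cl2/H2O, rt (1 in excess)
Reagents that add atoms: none
Why: Wittig olefination in which the formyl-stabilised ylide attacks only the aldehyde carbonyl of 1 and, as a stabilised ylide, should give the (E)-enal (acetyl trans to CHO), the geometry that later places the C5 acetyl cis to the C10 methyl.

Step 2
Reactants: 3 (E)-2-methyl-4-oxopent-2-enal; 4 (E)-1-(dimethylamino)-3-(tert-butyldimethylsilyloxy)buta-1,3-diene; 5 methyl (triphenylphosphoranylidene)acetate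
Product: 7 methyl (E)-3-[(1S,6R)-6-acetyl-4-(tert-butyldimethylsilyloxy)-2-(dimethylamino)-1-methylcyclohex-3-en-1-yl]prop-2-enoate, via cycloadduct aldehyde 6 (not isolated)
Conditions: (R,R)-1-naphthyl-TADDOL (20 mol%), toluene, −78 °C; then 5, −78 → 40 °C; filtration through basic alumina
Reagents that add atoms: none
Why: Hydrogen-bond-catalysed enantioselective Diels–Alder reaction in which the nucleophilic CH2 terminus of 4 bonds to the unsubstituted, acetyl-bearing alkene carbon (β to the stronger, catalyst-bound aldehyde acceptor) and the amino terminus to the formyl-bearing carbon, suprafacial addition to the (E)-dienophile fixing the C10 methyl cis to the C5 acetyl and the chiral diol the absolute sense at both centres; the stabilised ylide then olefinates only the aldehyde of 6 (Wittig reaction), leaving the ketone and the silyl enol ether.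

Step 3
Reactants: 7 methyl (E)-3-[(1S,6R)-6-acetyl-4-(tert-butyldimethylsilyloxy)-2-(dimethylamino)-1-methylcyclohex-3-en-1-yl]prop-2-enoate
Product: 8 methyl 3-[(1S,6R)-6-acetyl-4-(tert-butyldimethylsilyloxy)-2-(dimethylamino)-1-methylcyclohex-3-en-1-yl]propanoate
Conditions: H2 (1 atm), RhCl(PPh3)3 (5 mol%), toluene, rt
Reagents that add atoms: none
Why: Homogeneous hydrogenation should saturate the disubstituted conjugated C=C and leave the trisubstituted silyl enol ether, the ketone and the amine; done at this stage, no ring enone or isopropenyl group is present to compete.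

Step 4
Reactants: 8 methyl 3-[(1S,6R)-6-acetyl-4-(tert-butyldimethylsilyloxy)-2-(dimethylamino)-1-methylcyclohex-3-en-1-yl]propanoate
Product: 11 methyl 3-[(1R,6S)-1-methyl-4-oxo-6-(prop-1-en-2-yl)cyclohex-2-en-1-yl]propanoate, via isopropenyl silyl enol ether 9 (not isolated), via β-amino ketone 10 (not isolated)
Conditions: Ph3PCH3Br, KOtBu, THF, 0 °C → rt; then 48% aq. HF, MeCN, rt
Reagents that add atoms: methyltriphenylphosphonium bromide, C[P+](c1ccccc1)(c1ccccc1)c1ccccc1.[Br-]
Why: Wittig methylenation converts the methyl ketone (much faster than the ester) into the isopropenyl group while the ring ketone is still masked, addition of 8 to the cold ylide limiting enolisation at C5; HF then cleaves the silyl enol ether and the β-amino ketone loses dimethylamine by E1cB elimination to give the enone.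

Step 5
Reactants: 12 methyl glycolate
Product: 13 methyl 2-(trimethylsilyloxy)acetate
Conditions: TMSCl, Et3N, CH2Cl2, 0 °C → rt
Reagents that add atoms: chlorotrimethylsilane, C[Si](C)(C)Cl
Why: Routine O-silylation of a primary alcohol with a silyl chloride and an amine base.

Step 6
Reactants: 13 methyl 2-(trimethylsilyloxy)acetate
Product: 14 (Z)-1-methoxy-1,2-bis(trimethylsilyloxy)ethene
Conditions: LDA, TMSCl, THF, −78 °C → rt; distillation
Reagents that add atoms: chlorotrimethylsilane, C[Si](C)(C)Cl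
Why: Ester enolisation with lithium diisopropylamide and O-silylation of the enolate gives the ketene silyl acetal; its geometry (drawn Z) is of no consequence because C11 ends as a carbonyl carbon.

Step 7
Reactants: 11 methyl 3-[(1R,6S)-1-methyl-4-oxo-6-(prop-1-en-2-yl)cyclohex-2-en-1-yl]propanoate; 14 (Z)-1-methoxy-1,2-bis(trimethylsilyloxy)ethene; 15 3-methylbutanal
Product: 18 methyl 3-[(1S,2S)-5-(1-hydroxy-3-methylbutyl)-6-(1-hydroxy-2-methoxy-2-oxoethyl)-1-methyl-4-oxo-2-(prop-1-en-2-yl)cyclohexyl]propanoate, via Michael silyl enol ether 16 (not isolated), via bis(trimethylsilyl) aldol 17 (not isolated)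
Conditions: Ph3CSbCl6 (10 mol%), CH2Cl2, −78 → −40 °C; then 15, −78 °C; then 1 M HCl, THF, 0 °C
Reagents that add atoms: none
Why: Tandem Mukaiyama–Michael / Mukaiyama aldol reaction under trityl salt catalysis, in which the planar ketene silyl acetal adds to C9 of the activated enone (expected anti to the axial C10 methyl), the silyl enol ether so formed reacts at C8 with the aldehyde trans to the new C9 substituent, and dilute acid removes both silyl groups; the configurations at C8, C9, C11 and C14 do not matter.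

Step 8
Reactants: 18 methyl 3-[(1S,2S)-5-(1-hydroxy-3-methylbutyl)-6-(1-hydroxy-2-methoxy-2-oxoethyl)-1-methyl-4-oxo-2-(prop-1-en-2-yl)cyclohexyl]propanoate
Product: 19 methyl 3-[(1S,2S)-6-(2-methoxy-2-oxoacetyl)-1-methyl-5-(3-methylbutanoyl)-4-oxo-2-(prop-1-en-2-yl)cyclohexyl]propanoate
Conditions: Dess–Martin periodinane (2.5 equiv), CH2Cl2, 0 °C → rt
Reagents that add atoms: none
Why: Dess–Martin oxidation of both secondary alcohols (β-hydroxy ketone to β-diketone, α-hydroxy ester to α-keto ester) under neutral conditions that tolerate the alkene and the esters.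

Step 9
Reactants: 19 methyl 3-[(1S,2S)-6-(2-methoxy-2-oxoacetyl)-1-methyl-5-(3-methylbutanoyl)-4-oxo-2-(prop-1-en-2-yl)cyclohexyl]propanoate
Product: 21 methyl 3-[(1S,2S)-5,7,8-trihydroxy-1-methyl-4-oxo-6-(propan-2-yl)-2-(prop-1-en-2-yl)-1,2,3,4-tetrahydronaphthalen-1-yl]propanoate, via cyclohexanetrione 20 (not isolated)
Conditions: KOtBu (4 equiv), THF/tBuOH, 0 → 40 °C, argon; then degassed 1 M HCl
Reagents that add atoms: none
Why: Excess tert-butoxide converts 19 into its β-diketonate and, reversibly, into the C13 enolate of the isovaleryl ketone, which attacks the oxalyl ester carbon C12 and expels methoxide (Dieckmann condensation; the closest known type is the oxalate-ester Claisen condensation of ketones). Ring C (C8, C14, C13, C12, C11, C9) closes in a 6-exo-trig mode to trione 20, which enolises at C8, C9 and C13 to the benzene-1,2,4-triol, so the closure should be irreversible. No stereocentre is created: C8 and C9 become aromatic carbons, C10 is quaternary and C5–H is not α to a carbonyl, so C5 and C10 are not at risk. The step needs site selectivity among the enolisable positions C2, C6, C8, C9 and C13; it is supplied thermodynamically, because aldol additions to C11 and Claisen closures from C6 or C9 give bridged or quaternary products that cannot aromatise and should revert, whereas only the C13-to-C12 closure reaches the aromatic sink. The methyl oxalyl ester ensures that the methoxide set free cannot alter the side-chain methyl ester.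

Step 10
Reactants: 21 methyl 3-[(1S,2S)-5,7,8-trihydroxy-1-methyl-4-oxo-6-(propan-2-yl)-2-(prop-1-en-2-yl)-1,2,3,4-tetrahydronaphthalen-1-yl]propanoate
Product: 22 methyl 3-[(1S,2S)-7-hydroxy-1-methyl-4,5,8-trioxo-6-(propan-2-yl)-2-(prop-1-en-2-yl)-1,2,3,4,5,8-hexahydronaphthalen-1-yl]propanoate
Conditions: air (O2), EtOAc/pH 7 phosphate buffer, rt
Reagents that add atoms: none
Why: Autoxidation of an electron-rich benzene-1,2,4-triol to the 2-hydroxy-1,4-benzoquinone, which should be spontaneous in air and leaves C5 and C10 untouched.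

**Compound list**
1 | methylglyoxal (2-oxopropanal) | CC(=O)C=O | starting material
2 | 2-(triphenylphosphoranylidene)propanal | CC(C=O)=P(c1ccccc1)(c1ccccc1)c1ccccc1 | starting material
3 | (E)-2-methyl-4-oxopent-2-enal | CC(=O)/C=C(\C)C=O | intermediate
4 | (E)-1-(dimethylamino)-3-(tert-butyldimethylsilyloxy)buta-1,3-diene | CN(C)/C=C/C(=C)O[Si](C)(C)C(C)(C)C | starting material
5 | methyl (triphenylphosphoranylidene)acetate | COC(=O)C=P(c1ccccc1)(c1ccccc1)c1ccccc1 | starting material
6 | (1S,6R)-6-acetyl-4-(tert-butyldimethylsilyloxy)-2-(dimethylamino)-1-methylcyclohex-3-ene-1-carbaldehyde (C2 epimers) | CC(=O)[C@@H]1CC(O[Si](C)(C)C(C)(C)C)=CC(N(C)C)[C@@]1(C)C=O | intermediate (not isolated)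
7 | methyl (E)-3-[(1S,6R)-6-acetyl-4-(tert-butyldimethylsilyloxy)-2-(dimethylamino)-1-methylcyclohex-3-en-1-yl]prop-2-enoate | CC(=O)[C@@H]1CC(O[Si](C)(C)C(C)(C)C)=CC(N(C)C)[C@@]1(C)/C=C/C(=O)OC | intermediate
8 | methyl 3-[(1S,6R)-6-acetyl-4-(tert-butyldimethylsilyloxy)-2-(dimethylamino)-1-methylcyclohex-3-en-1-yl]propanoate | CC(=O)[C@@H]1CC(O[Si](C)(C)C(C)(C)C)=CC(N(C)C)[C@@]1(C)CCC(=O)OC | intermediate
9 | methyl 3-[(1S,6S)-4-(tert-butyldimethylsilyloxy)-2-(dimethylamino)-1-methyl-6-(prop-1-en-2-yl)cyclohex-3-en-1-yl]propanoate | C=C(C)[C@@H]1CC(O[Si](C)(C)C(C)(C)C)=CC(N(C)C)[C@@]1(C)CCC(=O)OC | intermediate (not isolated)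
10 | methyl 3-[(1S,6S)-2-(dimethylamino)-1-methyl-4-oxo-6-(prop-1-en-2-yl)cyclohexyl]propanoate | C=C(C)[C@@H]1CC(=O)CC(N(C)C)[C@@]1(C)CCC(=O)OC | intermediate (not isolated)
11 | methyl 3-[(1R,6S)-1-methyl-4-oxo-6-(prop-1-en-2-yl)cyclohex-2-en-1-yl]propanoate | C=C(C)[C@@H]1CC(=O)C=C[C@@]1(C)CCC(=O)OC | intermediate
12 | methyl glycolate | COC(=O)CO | starting material
13 | methyl 2-(trimethylsilyloxy)acetate | COC(=O)CO[Si](C)(C)C | intermediate
14 | (Z)-1-methoxy-1,2-bis(trimethylsilyloxy)ethene | CO/C(O[Si](C)(C)C)=C/O[Si](C)(C)C | intermediate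
15 | 3-methylbutanal (isovaleraldehyde) | CC(C)CC=O | starting material
16 | methyl 3-[(1S,2S)-6-[2-methoxy-2-oxo-1-(trimethylsilyloxy)ethyl]-1-methyl-2-(prop-1-en-2-yl)-4-(trimethylsilyloxy)cyclohex-4-en-1-yl]propanoate | C=C(C)[C@@H]1CC(O[Si](C)(C)C)=C[C@@H](C(O[Si](C)(C)C)C(=O)OC)[C@@]1(C)CCC(=O)OC | intermediate (not isolated)
17 | methyl 3-[(1S,2S)-6-[2-methoxy-2-oxo-1-(trimethylsilyloxy)ethyl]-1-methyl-5-[3-methyl-1-(trimethylsilyloxy)butyl]-4-oxo-2-(prop-1-en-2-yl)cyclohexyl]propanoate | C=C(C)[C@@H]1CC(=O)[C@H](C(CC(C)C)O[Si](C)(C)C)[C@@H](C(O[Si](C)(C)C)C(=O)OC)[C@@]1(C)CCC(=O)OC | intermediate (not isolated)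
18 | methyl 3-[(1S,2S)-5-(1-hydroxy-3-methylbutyl)-6-(1-hydroxy-2-methoxy-2-oxoethyl)-1-methyl-4-oxo-2-(prop-1-en-2-yl)cyclohexyl]propanoate | C=C(C)[C@@H]1CC(=O)[C@H](C(O)CC(C)C)[C@@H](C(O)C(=O)OC)[C@@]1(C)CCC(=O)OC | intermediate
19 | methyl 3-[(1S,2S)-6-(2-methoxy-2-oxoacetyl)-1-methyl-5-(3-methylbutanoyl)-4-oxo-2-(prop-1-en-2-yl)cyclohexyl]propanoate | C=C(C)[C@@H]1CC(=O)[C@H](C(=O)CC(C)C)[C@@H](C(=O)C(=O)OC)[C@@]1(C)CCC(=O)OC | intermediate
20 | methyl 3-[(1S,2S)-1-methyl-4,5,7,8-tetraoxo-6-(propan-2-yl)-2-(prop-1-en-2-yl)decahydronaphthalen-1-yl]propanoate | C=C(C)[C@@H]1CC(=O)C2C(=O)C(C(C)C)C(=O)C(=O)C2[C@@]1(C)CCC(=O)OC | intermediate (not isolated)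
21 | methyl 3-[(1S,2S)-5,7,8-trihydroxy-1-methyl-4-oxo-6-(propan-2-yl)-2-(prop-1-en-2-yl)-1,2,3,4-tetrahydronaphthalen-1-yl]propanoate | C=C(C)[C@@H]1CC(=O)c2c(O)c(C(C)C)c(O)c(O)c2[C@@]1(C)CCC(=O)OC | intermediate
22 | methyl 3-[(1S,2S)-7-hydroxy-1-methyl-4,5,8-trioxo-6-(propan-2-yl)-2-(prop-1-en-2-yl)-1,2,3,4,5,8-hexahydronaphthalen-1-yl]propanoate | C=C(C)[C@@H]1CC(=O)C2=C(C(=O)C(O)=C(C(C)C)C2=O)[C@@]1(C)CCC(=O)OC | target

**Step count**
Total: 10 steps. Longest linear sequence: 8 steps (1, 2, 3, 4, 7, 8, 9, 10); steps 5 and 6 form the side branch.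

**Steps most likely to fail**

Step 9 (key step). Deprotonation at C8 and C9 may turn the oxalyl unit into an enolate-conjugated, poorly electrophilic ester and leave the C13 enolate as a minor equilibrium component, so that reversible aldol and retro-Claisen processes consume the material before ring closure. The fallback oxidises before closing the ring and sets out from 19. Selenenylation at the β-dicarbonyl carbon C8 (PhSeCl, pyridine, CH2Cl2, 0 °C) should give the selenide F1. Oxidation with H2O2 gives the selenoxide F2, which eliminates towards C9–H to the ene-trione F3 (C8=C9). In F3 neither C8 nor C9 carries hydrogen, so the C13 enolate (KOtBu or DBU, THF, 0 °C) is the only ketone enolate that can reach an ester. The same C13-to-C12 Dieckmann closure, with the ring alkene holding both arms cis, then delivers the enolate of the hydroxyquinone directly, and the route is rejoined at 22.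

Step 7. Michael addition at C9, a neopentyl-type carbon next to quaternary C10, may be slow, so that the acid-labile ketene acetal is consumed or the intermediate silyl enol ether is protodesilylated before the aldol step. The fallback is an anionic acyl-anion route without Lewis acid and sets out from 11. Commercial ethyl 1,3-dithiane-2-carboxylate is transesterified (NaOMe, MeOH) to methyl 1,3-dithiane-2-carboxylate F4. Its lithium salt (LDA, THF, −78 → 0 °C) should add 1,4 to 11 under thermodynamic control, and the lithium enolate is trapped at −78 °C with 15 to give the dithiane aldol F5. Dess–Martin oxidation gives the dithiane β-diketone F6, and PhI(OCOCF3)2 in aqueous MeCN hydrolyses the dithiane to return the route at 19.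

Step 2. Facial discrimination may be insufficient because the trisubstituted dienophile offers the diol catalyst two carbonyl acceptors, and hetero-Diels–Alder addition across the aldehyde may compete. The fallback replaces catalyst control by auxiliary control and sets out from 3. (2R,5R)-2,5-Diphenylpyrrolidine (the antipode if the sense of induction requires it) and 4-methoxybut-3-en-2-one give the vinylogous amide F7, and potassium hexamethyldisilazide/TBSCl (THF, −78 °C) gives the chiral diene F8. Thermal cycloaddition with 3 (toluene, −20 °C → rt) gives the cycloadduct F9. The sequence of steps 2–4 then follows: ylide 5 gives the acrylate F10; H2 with RhCl(PPh3)3 gives the propanoate F11; Ph3P=CH2 gives the isopropenyl compound F12; HF gives the β-amino ketone F13, which eliminates the recoverable pyrrolidine and returns the route at 11.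

**Further compounds**
F1 | step 9 | methyl 3-[(1S,2S)-6-(2-methoxy-2-oxoacetyl)-1-methyl-5-(3-methylbutanoyl)-4-oxo-5-(phenylselanyl)-2-(prop-1-en-2-yl)cyclohexyl]propanoate | C=C(C)[C@@H]1CC(=O)C([Se]c2ccccc2)(C(=O)CC(C)C)[C@@H](C(=O)C(=O)OC)[C@@]1(C)CCC(=O)OC
F2 | step 9 | corresponding selenoxide, methyl 3-[(1S,2S)-6-(2-methoxy-2-oxoacetyl)-1-methyl-5-(3-methylbutanoyl)-4-oxo-5-(phenylseleninyl)-2-(prop-1-en-2-yl)cyclohexyl]propanoate | C=C(C)[C@@H]1CC(=O)C([Se](=O)c2ccccc2)(C(=O)CC(C)C)[C@@H](C(=O)C(=O)OC)[C@@]1(C)CCC(=O)OC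
F3 | step 9 | methyl 3-[(1S,6S)-2-(2-methoxy-2-oxoacetyl)-1-methyl-3-(3-methylbutanoyl)-4-oxo-6-(prop-1-en-2-yl)cyclohex-2-en-1-yl]propanoate | C=C(C)[C@@H]1CC(=O)C(C(=O)CC(C)C)=C(C(=O)C(=O)OC)[C@@]1(C)CCC(=O)OC
F4 | step 7 | methyl 1,3-dithiane-2-carboxylate | COC(=O)C1SCCCS1
F5 | step 7 | methyl 2-[(1R,2S)-6-(1-hydroxy-3-methylbutyl)-2-(3-methoxy-3-oxopropyl)-2-methyl-5-oxo-3-(prop-1-en-2-yl)cyclohexyl]-1,3-dithiane-2-carboxylate | C=C(C)[C@@H]1CC(=O)[C@H](C(O)CC(C)C)[C@@H](C2(C(=O)OC)SCCCS2)[C@@]1(C)CCC(=O)OC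
F6 | step 7 | methyl 2-[(1R,2S)-2-(3-methoxy-3-oxopropyl)-2-methyl-6-(3-methylbutanoyl)-5-oxo-3-(prop-1-en-2-yl)cyclohexyl]-1,3-dithiane-2-carboxylate | C=C(C)[C@@H]1CC(=O)[C@H](C(=O)CC(C)C)[C@@H](C2(C(=O)OC)SCCCS2)[C@@]1(C)CCC(=O)OC
F7 | step 2 | (E)-4-[(2R,5R)-2,5-diphenylpyrrolidin-1-yl]but-3-en-2-one | CC(=O)/C=C/N1[C@@H](c2ccccc2)CC[C@@H]1c1ccccc1
F8 | step 2 | (2R,5R)-1-[(E)-3-(tert-butyldimethylsilyloxy)buta-1,3-dien-1-yl]-2,5-diphenylpyrrolidine | C=C(O[Si](C)(C)C(C)(C)C)/C=C/N1[C@@H](c2ccccc2)CC[C@@H]1c1ccccc1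
F9 | step 2 | (1S,6R)-6-acetyl-4-(tert-butyldimethylsilyloxy)-2-[(2R,5R)-2,5-diphenylpyrrolidin-1-yl]-1-methylcyclohex-3-ene-1-carbaldehyde | CC(=O)[C@@H]1CC(O[Si](C)(C)C(C)(C)C)=CC(N2[C@@H](c3ccccc3)CC[C@@H]2c2ccccc2)[C@@]1(C)C=O
F10 | step 2 | methyl (E)-3-[(1S,6R)-6-acetyl-4-(tert-butyldimethylsilyloxy)-2-[(2R,5R)-2,5-diphenylpyrrolidin-1-yl]-1-methylcyclohex-3-en-1-yl]prop-2-enoate | CC(=O)[C@@H]1CC(O[Si](C)(C)C(C)(C)C)=CC(N2[C@@H](c3ccccc3)CC[C@@H]2c2ccccc2)[C@@]1(C)/C=C/C(=O)OC
F11 | step 2 | methyl 3-[(1S,6R)-6-acetyl-4-(tert-butyldimethylsilyloxy)-2-[(2R,5R)-2,5-diphenylpyrrolidin-1-yl]-1-methylcyclohex-3-en-1-yl]propanoate | CC(=O)[C@@H]1CC(O[Si](C)(C)C(C)(C)C)=CC(N2[C@@H](c3ccccc3)CC[C@@H]2c2ccccc2)[C@@]1(C)CCC(=O)OC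
F12 | step 2 | methyl 3-[(1S,6S)-4-(tert-butyldimethylsilyloxy)-2-[(2R,5R)-2,5-diphenylpyrrolidin-1-yl]-1-methyl-6-(prop-1-en-2-yl)cyclohex-3-en-1-yl]propanoate | C=C(C)[C@@H]1CC(O[Si](C)(C)C(C)(C)C)=CC(N2[C@@H](c3ccccc3)CC[C@@H]2c2ccccc2)[C@@]1(C)CCC(=O)OC
F13 | step 2 | methyl 3-[(1S,6S)-2-[(2R,5R)-2,5-diphenylpyrrolidin-1-yl]-1-methyl-4-oxo-6-(prop-1-en-2-yl)cyclohexyl]propanoate | C=C(C)[C@@H]1CC(=O)CC(N2[C@@H](c3ccccc3)CC[C@@H]2c2ccccc2)[C@@]1(C)CCC(=O)OC
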